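The route rests on reading O1–C2(=O) of the tetronic acid ring (the five-membered lactone O1–C2–C3–C4–C5) as one molecule of CO2 held between nucleophilic C3 and electrophilic C5, and the C5–O/C6–OH pair as a former terminal epoxide. The key step is a formal (3+2) annulation. The magnesium chelate of an acyclic (R)-epoxy 1,3-diketone is carboxylated at its central carbon (C3–C2), and the new carboxylate opens the epoxide at C5 with inversion (O1–C5). One operation closes the ring, sets C5 as S and frees the CH2OH group without protecting groups. The precursor arises from a crossed Claisen condensation of an anteiso methyl ketone with methyl (R)-glycidate.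

Key step: step 4

Remark: ring atoms are numbered O1, C2 (lactone C=O), C3 (acyl-bearing), C4 (enol carbon) and C5 (stereocentre), with C6 the CH2OH carbon. The target is handled as the enol tautomer drawn, because 3-acyltetronic acids equilibrate between enol forms without touching C5.

Step 1
Reactants: 1 (S)-1-bromo-2-methylbutane; 2 12-bromododecanoic acid
Product: 5 (S)-14-methylhexadecanoic acid, via Grignard reagent 3 (not isolated), via magnesium carboxylate 4 (not isolated)
Conditions: 1, Mg, THF, 40 °C (gives 3); 2, MeMgCl (1.0 equiv), THF, −20 °C (gives 4); then 3 (1.3 equiv), Li2CuCl4 (3 mol %), THF–NMP, −20 to 20 °C; 1 M HCl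
Reagents that add atoms: none
Why: Copper-catalysed Kochi-type cross-coupling of an alkyl Grignard reagent with a primary alkyl bromide tolerates the preformed magnesium carboxylate, and the stereocentre of 1 lies β to the C–Mg bond and is not touched.

Step 2
Reactants: 5 (S)-14-methylhexadecanoic acid
Product: 7 (S)-15-methylheptadecan-2-one, via dilithium gem-diolate 6 (not isolated)
Conditions: MeLi (2.2 equiv), Et2O–THF, 0 °C to rt; inverse quench into cold 1 M HCl
Reagents that add atoms: methyllithium, [Li]C
Why: In this methyl ketone synthesis from a carboxylic acid, addition of methyllithium to the lithium carboxylate stops at the stable geminal dilithium diolate, which collapses to the ketone only on aqueous quench.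

Step 3
Reactants: 7 (S)-15-methylheptadecan-2-one; 8 methyl (R)-glycidate
Product: 10 (16S)-16-methyl-1-[(2R)-oxiran-2-yl]octadecane-1,3-dione, via terminal lithium enolate 9 (not isolated)
Conditions: LiHMDS (2.1 equiv), THF, −78 °C; 8 (1.1 equiv), −78 to −30 °C; AcOH in THF at −78 °C, pH 5 buffer; short silica plug, used promptly
Reagents that add atoms: none
Why: In this crossed Claisen condensation, kinetic deprotonation at the methyl group gives the terminal enolate, which attacks the activated and practically non-enolisable α-oxygenated ester faster than the epoxide at low temperature, the second equivalent of base stores the product as its chelated lithium diketonate, and the epoxide stereocentre takes no part.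

Step 4
Reactants: 10 (16S)-16-methyl-1-[(2R)-oxiran-2-yl]octadecane-1,3-dione; 11 carbon dioxide
Product: 14 (5S)-4-hydroxy-5-(hydroxymethyl)-3-[(14S)-14-methylhexadecanoyl]furan-2(5H)-one (target), via magnesium diketonate chelate 12 (not isolated), via magnesium enolate-carboxylate 13 (not isolated)
Conditions: Mg(OTf)2 (1.2 equiv), dry MeCN, CO2 (10 bar, saturated before the base is added), i-Pr2NEt (2.5 equiv), 0 to 40 °C; cold 1 M HCl
Reagents that add atoms: carbon dioxide (11), O=C=O
Why: Proposed new method: soft enolisation by divalent magnesium and i-Pr2NEt gives the U-shaped chelate 12, whose central carbon C3 adds reversibly to CO2, loss of the now very acidic C3–H locks the adduct as the enolate-carboxylate 13, and its carboxylate oxygen attacks the epoxide CH (C5) from the rear, the strain released paying for the uphill carboxylation and the freed alkoxide ending as CH2OH after acidic work-up. The closest known reaction types are the magnesium salt/amine (or methyl magnesium carbonate) carboxylation of ketones with CO2, the silver-catalysed CO2 incorporation into conjugated ynones in which an enolate-derived carboxylate closes a tetronic acid ring onto an alkyne, and the thermal closure of γ-halo acetoacetates to tetronic acids; a 1,3-diketonate as carbon nucleophile combined with an epoxide as trap has not been shown. The only ring formed, the five-membered lactone O1–C2–C3–C4–C5, closes in the 5-exo-tet mode. C5 is the only new stereocentre and is controlled by stereospecific SN2 inversion of the (R)-epoxide carbon to S, while the anionic diketonate keeps C5–H from enolising and C14 of the side chain is a spectator. The step needs carboxylative closure to beat direct attack of the distal enolate oxygen on C5 (furanone formation) and 5-exo to beat 6-endo opening at C6: the chelate ties both enolate oxygens to magnesium with the distal one turned away from C5, places the C3 carboxylate syn to C5, and lets the O4-bound magnesium bind the epoxide oxygen so that the C5–O bond lies anti to the incoming carboxylate. Carboxylation at oxygen or at the chain α-CH2 is reversible and has no unstrained exit, the halide-free salt excludes halohydrin formation and double inversion, and every atom of 10 and 11 ends up in 14.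

Compound list
1 | (S)-1-bromo-2-methylbutane | CC[C@H](C)CBr | starting material
2 | 12-bromododecanoic acid | OC(=O)CCCCCCCCCCCBr | starting material
3 | (S)-2-methylbutylmagnesium bromide | CC[C@H](C)C[Mg]Br | intermediate
4 | chloromagnesium 12-bromododecanoate | [O-]C(=O)CCCCCCCCCCCBr.[Mg+2].[Cl-] | intermediate
5 | (S)-14-methylhexadecanoic acid | CC[C@H](C)CCCCCCCCCCCCC(=O)O | intermediate
6 | dilithium (S)-15-methylheptadecane-2,2-diolate | CC[C@H](C)CCCCCCCCCCCCC(C)([O-])[O-].[Li+].[Li+] | intermediate
7 | (S)-15-methylheptadecan-2-one | CC[C@H](C)CCCCCCCCCCCCC(=O)C | intermediate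
8 | methyl (R)-glycidate (methyl (2R)-oxirane-2-carboxylate) | COC(=O)[C@H]1CO1 | starting material
9 | lithium (S)-15-methylheptadec-1-en-2-olate | CC[C@H](C)CCCCCCCCCCCCC(=C)[O-].[Li+] | intermediate
10 | (16S)-16-methyl-1-[(2R)-oxiran-2-yl]octadecane-1,3-dione | CC[C@H](C)CCCCCCCCCCCCC(=O)CC(=O)[C@H]1CO1 | intermediate
11 | carbon dioxide | O=C=O | starting material
12 | magnesium triflate chelate of the (Z)-enolate of 10 | CC[C@H](C)CCCCCCCCCCCCC(=O)/C=C(\[O-])[C@H]1CO1.[Mg+2].[O-]S(=O)(=O)C(F)(F)F | intermediate
13 | magnesium salt of the C3-carboxylated enolate of 10 (carboxylate syn to the epoxide carbon) | CC[C@H](C)CCCCCCCCCCCCC(=O)/C(C(=O)[O-])=C(\[O-])[C@H]1CO1.[Mg+2] | intermediate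
14 | (5S)-4-hydroxy-5-(hydroxymethyl)-3-[(14S)-14-methylhexadecanoyl]furan-2(5H)-one | CC[C@H](C)CCCCCCCCCCCCC(=O)C1=C(O)[C@H](CO)OC1=O | target

Total step count: 4. Longest linear sequence: 4 steps (1 or 2 → 5 → 7 → 10 → 14).

Steps most likely to fail

Step 4. The carboxylation equilibrium of the stabilised diketonate may lie too far on the side of free CO2. Direct closure of an enolate oxygen onto the epoxide, opening at the terminal carbon in the 6-endo sense, or slow Lewis-acid degradation of the epoxide could then overtake the carboxylative closure. The fallback is a Lacey–Dieckmann construction by known chemistry that sets out from 5 and comes back at 14. Acid 5 is condensed with Meldrum's acid (DCC, DMAP, CH2Cl2) to the acyl Meldrum's acid F1. Commercial methyl (S)-glycidate is opened at its terminal carbon with benzyl alcohol (cat. BF3·OEt2) to methyl (S)-3-(benzyloxy)-2-hydroxypropanoate F2. Heating F1 with F2 in toluene traps the acylketene and gives the β-keto ester F3. TBAF in THF should close F3 to the O-benzyl tetronic acid F4, with C5 carried over from F2 with retention. Hydrogenolysis (H2, Pd/C, EtOAc) then gives 14.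

Step 3. Several processes could erode the condensation:
- proton transfer from the forming diketone to unreacted enolate;
- attack of the enolate, the amide base or the liberated methoxide on the epoxide;
- premature closure of an enolate oxygen onto the epoxide during warming or work-up.

The fallback replaces acylation by aldol addition and oxidation, sets out from 7 and comes back at 10. Commercial (S)-glycidol is oxidised (TEMPO, PhI(OAc)2, CH2Cl2) to (R)-oxirane-2-carbaldehyde F5, whose solution is used directly. Enolate 9, made from 7 with LDA (1.05 equiv, THF, −78 °C), adds to F5 at −78 °C to give the β-hydroxy ketone F6 as carbinol epimers, which is of no consequence. Dess–Martin periodinane in NaHCO3-buffered CH2Cl2 oxidises F6 to 10.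

Step 1. Slow cross-coupling of the β-branched Grignard reagent may let homocoupling, halogen–metal exchange and reduction of the bromide take over. The fallback is a Wittig olefination followed by hydrogenation, sets out from 2 and comes back at 5. Heating 2 with PPh3 in MeCN gives (11-carboxyundecyl)triphenylphosphonium bromide F7. (S)-2-Methylbutan-1-ol is oxidised (TEMPO, NaOCl, CH2Cl2–water, 0 °C) to (S)-2-methylbutanal F8, which is used at once to avoid epimerisation. The ylide from F7 (NaHMDS, 2.1 equiv, THF, −78 °C) reacts with F8 to give (12Z,14S)-14-methylhexadec-12-enoic acid F9. Hydrogenation (H2, Pd/C, EtOAc) then gives 5.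

Further compounds
F1 | step 4 | 5-[(14S)-1-hydroxy-14-methylhexadecylidene]-2,2-dimethyl-1,3-dioxane-4,6-dione | CC[C@H](C)CCCCCCCCCCCCC(O)=C1C(=O)OC(C)(C)OC1=O
F2 | step 4 | methyl (S)-3-(benzyloxy)-2-hydroxypropanoate | COC(=O)[C@@H](O)COCc1ccccc1
F3 | step 4 | (2S)-3-(benzyloxy)-1-methoxy-1-oxopropan-2-yl (16S)-16-methyl-3-oxooctadecanoate | CC[C@H](C)CCCCCCCCCCCCC(=O)CC(=O)O[C@@H](COCc1ccccc1)C(=O)OC
F4 | step 4 | (5S)-5-[(benzyloxy)methyl]-4-hydroxy-3-[(14S)-14-methylhexadecanoyl]furan-2(5H)-one | CC[C@H](C)CCCCCCCCCCCCC(=O)C1=C(O)[C@H](COCc2ccccc2)OC1=O
F5 | step 3 | (R)-oxirane-2-carbaldehyde | O=C[C@H]1CO1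
F6 | step 3 | (16S)-1-hydroxy-16-methyl-1-[(2R)-oxiran-2-yl]octadecan-3-one (both C1 epimers) | CC[C@H](C)CCCCCCCCCCCCC(=O)CC(O)[C@H]1CO1
F7 | step 1 | (11-carboxyundecyl)triphenylphosphonium bromide | OC(=O)CCCCCCCCCCC[P+](c1ccccc1)(c1ccccc1)c1ccccc1.[Br-]
F8 | step 1 | (S)-2-methylbutanal | CC[C@H](C)C=O
F9 | step 1 | (12Z,14S)-14-methylhexadec-12-enoic acid | CC[C@H](C)/C=C\CCCCCCCCCCC(=O)O
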